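**Retrosynthetic overview**

1. Numbering: C1 (CH2Br), C2 (carbinol), C3=C4 (Z-alkene, methyl on C3), C5 (allylic CH2), ring C6 (CH)–C7 (=C14H2)–C8–C9–C10 (CHBr)–C11 (CMe2). The strategy rests on the exocyclic methylidene C7=C14 lying next to the ring methine C6, whose arm C5–C4 can be an acetate: the footprint of an alkenyl radical at C7 closing 6-exo onto C6 of an enoate C6=C5–C4O2Et.
2. C3=C4 is cut by a Z-selective Wittig reaction between the ring phosphonium salt 18 (C4–C11, C14) and the (R)-glycerate-derived methyl ketone 21 (C1–C3 and the C3 methyl); the C1 bromide comes last, through the primary sulfonate.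
3. The C10 bromide is traced to the C10 oxygen of the cyclised ester 12 with net retention (oxidation, reagent-controlled reduction, Appel inversion), carried out once the ester has been reduced.
4. Key disconnection C6–C7: tin-hydride cyclisation of the alkenyl iodide/enoate 11 gives 12; it forms the only ring (the cyclohexane C6–C11) and sets C6 from C10.
5. 11 comes from 4-iodopent-4-enal 3, the isobutyrate ketene silyl acetal 4 (asymmetric Mukaiyama aldol sets C10 and brings C11) and triethyl phosphonoacetate 10 (C5, C4).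

Key step: step 8

Assumption (remark on the chemistry): the oxazaborolidinone from N-tosyl-D-valine is taken to give the (3S)-aldol with an unbranched aliphatic aldehyde; if the opposite sense were found, the L-valine-derived catalyst would be used in step 3 with nothing else changed.

**Route**

Step 1
Reactants: 1 pent-4-yn-1-ol
Product: 2 4-iodopent-4-en-1-ol
Conditions: NaI, Me3SiCl, H2O, MeCN, 0 °C → rt
Reagents that add atoms: sodium iodide, [Na+].[I-]
Why: Markovnikov hydroiodination: HI generated in the flask adds across the terminal alkyne to give the 2-iodoalk-1-ene, and the transient silyl ether of the hydroxyl is lost on aqueous work-up.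

Step 2
Reactants: 2 4-iodopent-4-en-1-ol
Product: 3 4-iodopent-4-enal
Conditions: Dess–Martin periodinane, CH2Cl2, 0 °C → rt
Reagents that add atoms: none
Why: Dess–Martin oxidation takes the primary alcohol to the aldehyde under near-neutral conditions that leave the alkenyl iodide untouched.

Step 3
Reactants: 3 4-iodopent-4-enal; 4 1-methoxy-2-methyl-1-(trimethylsilyloxy)prop-1-ene
Product: 6 methyl (3S)-3-hydroxy-6-iodo-2,2-dimethylhept-6-enoate, via trimethylsilyl ether 5 (not isolated)
Conditions: oxazaborolidinone from N-tosyl-D-valine and BH3·THF (20 mol %), EtNO2, −78 °C, slow addition of 3; then 1 M HCl, THF, rt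
Reagents that add atoms: none
Why: Catalytic asymmetric Mukaiyama aldol: the chiral boron Lewis acid binds the aldehyde and shields one face, so the ketene acetal should add to give the (3S)-carbinol (future C10) next to the new quaternary carbon (C11); silyl transfer to the aldolate oxygen turns the catalyst over and acid frees the alcohol.

Step 4
Reactants: 6 methyl (3S)-3-hydroxy-6-iodo-2,2-dimethylhept-6-enoate
Product: 7 methyl (3S)-3-[(tert-butyldimethylsilyl)oxy]-6-iodo-2,2-dimethylhept-6-enoate
Conditions: tBuMe2SiOTf, 2,6-lutidine, CH2Cl2, −78 → 0 °C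
Reagents that add atoms: tert-butyldimethylsilyl trifluoromethanesulfonate, CC(C)(C)[Si](C)(C)OS(=O)(=O)C(F)(F)F
Why: Silylation of the hindered secondary alcohol with the silyl triflate installs the bulky ether that later holds the equatorial position at C10 in the ring closure.

Step 5
Reactants: 7 methyl (3S)-3-[(tert-butyldimethylsilyl)oxy]-6-iodo-2,2-dimethylhept-6-enoate
Product: 8 (3S)-3-[(tert-butyldimethylsilyl)oxy]-6-iodo-2,2-dimethylhept-6-en-1-ol
Conditions: iBu2AlH, CH2Cl2, −78 → 0 °C; aq. KNaC4H4O6
Reagents that add atoms: none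
Why: Hydride reduction of the ester fully to the primary alcohol avoids the uncertain half-reduction of a hindered ester; the alkenyl iodide and silyl ether are inert to iBu2AlH at this temperature.

Step 6
Reactants: 8 (3S)-3-[(tert-butyldimethylsilyl)oxy]-6-iodo-2,2-dimethylhept-6-en-1-ol
Product: 9 (3S)-3-[(tert-butyldimethylsilyl)oxy]-6-iodo-2,2-dimethylhept-6-enal
Conditions: Dess–Martin periodinane, CH2Cl2, rt
Reagents that add atoms: none
Why: Dess–Martin oxidation gives an aldehyde with no α-hydrogen, so it can neither enolise nor epimerise.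

Step 7
Reactants: 9 (3S)-3-[(tert-butyldimethylsilyl)oxy]-6-iodo-2,2-dimethylhept-6-enal; 10 triethyl phosphonoacetate
Product: 11 ethyl (2E,5S)-5-[(tert-butyldimethylsilyl)oxy]-8-iodo-4,4-dimethylnona-2,8-dienoate
Conditions: NaH, THF, 0 °C → rt
Reagents that add atoms: none
Why: Horner–Wadsworth–Emmons olefination of the non-enolisable aldehyde with the stabilised phosphonate anion should give the (E)-enoate, placing the acceptor carbons C6=C5 and the ester carbon C4.

Step 8
Reactants: 11 ethyl (2E,5S)-5-[(tert-butyldimethylsilyl)oxy]-8-iodo-4,4-dimethylnona-2,8-dienoate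
Product: 12 ethyl 2-[(1R,3S)-3-[(tert-butyldimethylsilyl)oxy]-2,2-dimethyl-6-methylidenecyclohexyl]acetate
Conditions: Bu3SnH (1.3 equiv, syringe pump), azobisisobutyronitrile (0.2 equiv), PhH (5 mM), 80 °C; then aq. KF
Reagents that add atoms: none
Why: Bu3Sn• removes iodine from C7 and the σ-alkenyl radical adds to C6, the β-carbon of the enoate, forming the C6–C7 bond; the α-ester radical at C5 then takes hydrogen from Bu3SnH and carries the chain. This is the tin-hydride cyclisation of a 2-iodoalk-1-ene-derived alkenyl radical onto an acrylate-type acceptor, a known reaction class. The cyclohexane ring (C6–C7–C8–C9–C10–C11) closes in the 6-exo-trig mode through a chair-like transition state. The new stereocentre C6 is controlled by C10: the bulky silyloxy group and the enoate arm should both sit equatorial, which gives the cis (1R,3S) isomer. Ring closure must outrun hydrogen transfer to the alkenyl radical and 6-exo must beat 7-endo attack; slow stannane addition at high dilution, the gem-dimethyl group at C11 (which also offers no hydrogen for a 1,5-shift) and the match of a nucleophilic σ-radical with the electron-poor β-carbon secure this. Any trans isomer is removed at 12 or 13, because after oxidation at C10 the two C6 epimers would become enantiomers.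

Step 9
Reactants: 12 ethyl 2-[(1R,3S)-3-[(tert-butyldimethylsilyl)oxy]-2,2-dimethyl-6-methylidenecyclohexyl]acetate
Product: 13 ethyl 2-[(1R,3S)-3-hydroxy-2,2-dimethyl-6-methylidenecyclohexyl]acetate
Conditions: aq. HF (48 %), MeCN, 0 °C → rt
Reagents that add atoms: none
Why: Acidic fluoride desilylation is chosen over a basic fluoride source so that no alkoxide forms cis to the ester arm, which could lactonise.

Step 10
Reactants: 13 ethyl 2-[(1R,3S)-3-hydroxy-2,2-dimethyl-6-methylidenecyclohexyl]acetate
Product: 14 ethyl 2-[(1R)-2,2-dimethyl-6-methylidene-3-oxocyclohexyl]acetate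
Conditions: Dess–Martin periodinane, CH2Cl2, rt
Reagents that add atoms: none
Why: Dess–Martin oxidation of the secondary alcohol erases C10 while C6, which is not α to any carbonyl group, keeps its configuration.

Step 11
Reactants: 14 ethyl 2-[(1R)-2,2-dimethyl-6-methylidene-3-oxocyclohexyl]acetate
Product: 15 ethyl 2-[(1R,3R)-3-hydroxy-2,2-dimethyl-6-methylidenecyclohexyl]acetate
Conditions: (S)-Me-CBS [(3aS)-1-methyl-3,3-diphenyltetrahydro-1H,3H-pyrrolo[1,2-c][1,3,2]oxazaborole, 0.3 equiv], catecholborane, toluene, −78 → −30 °C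
Reagents that add atoms: none
Why: Corey–Bakshi–Shibata reduction: the catalyst tells the quaternary C11 flank (large) from the C9 methylene (small) and should give the (10R)-carbinol, trans to the C6 arm, by reagent control; a bulky hydride is avoided because with C10 trigonal the ring can flip to the axial-arm conformer, so substrate control is unreliable, and catecholborane spares the methylidene and the ester.

Step 12
Reactants: 15 ethyl 2-[(1R,3R)-3-hydroxy-2,2-dimethyl-6-methylidenecyclohexyl]acetate
Product: 16 (1R,3R)-3-(2-hydroxyethyl)-2,2-dimethyl-4-methylidenecyclohexan-1-ol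
Conditions: iBu2AlH, CH2Cl2, −78 → 0 °C; aq. KNaC4H4O6
Reagents that add atoms: none
Why: Hydride reduction of the ester to the primary alcohol removes the carbonyl oxygen that could otherwise capture C10 from the rear (lactonisation) during the substitution that follows.

Step 13
Reactants: 16 (1R,3R)-3-(2-hydroxyethyl)-2,2-dimethyl-4-methylidenecyclohexan-1-ol
Product: 17 (1S,3R)-1-bromo-3-(2-bromoethyl)-2,2-dimethyl-4-methylidenecyclohexane
Conditions: CBr4, PPh3 (excess), CH2Cl2, 0 °C → 40 °C
Reagents that add atoms: tetrabromomethane, BrC(Br)(Br)Br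
Why: Appel reaction: the primary carbinol is brominated first, then the axial C10 alkoxyphosphonium ion is displaced by bromide with inversion (SN2), turning the trans (10R) alcohol into the (10S) bromide cis to the arm with both groups equatorial, a substitution known for axial carbinols next to a gem-dimethyl carbon.

Step 14
Reactants: 17 (1S,3R)-1-bromo-3-(2-bromoethyl)-2,2-dimethyl-4-methylidenecyclohexane
Product: 18 {2-[(1R,3S)-3-bromo-2,2-dimethyl-6-methylidenecyclohexyl]ethyl}triphenylphosphonium bromide
Conditions: PPh3, MeCN, reflux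
Reagents that add atoms: triphenylphosphine, c1ccc(cc1)P(c1ccccc1)c1ccccc1
Why: Quaternisation (SN2) of PPh3 occurs only at the primary bromide; the secondary bromide beside the quaternary carbon is inert to the phosphine.

Step 15
Reactants: 19 methyl (4R)-2,2-dimethyl-1,3-dioxolane-4-carboxylate
Product: 20 (4R)-N-methoxy-N,2,2-trimethyl-1,3-dioxolane-4-carboxamide
Conditions: MeNH(OMe)·HCl, iPrMgCl, THF, −20 °C
Reagents that add atoms: N,O-dimethylhydroxylamine hydrochloride, CNOC.Cl
Why: Weinreb amide formation by aminolysis of the ester with the magnesium amide at low temperature, conditions that should not disturb the α-alkoxy stereocentre.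

Step 16
Reactants: 20 (4R)-N-methoxy-N,2,2-trimethyl-1,3-dioxolane-4-carboxamide
Product: 21 1-[(4R)-2,2-dimethyl-1,3-dioxolan-4-yl]ethan-1-one
Conditions: MeMgBr, THF, −78 → 0 °C; aq. NH4Cl
Reagents that add atoms: methylmagnesium bromide, C[Mg]Br
Why: Grignard addition to the Weinreb amide stops at the ketone because the chelated tetrahedral intermediate survives until work-up.

Step 17
Reactants: 18 {2-[(1R,3S)-3-bromo-2,2-dimethyl-6-methylidenecyclohexyl]ethyl}triphenylphosphonium bromide; 21 1-[(4R)-2,2-dimethyl-1,3-dioxolan-4-yl]ethan-1-one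
Product: 23 (4S)-4-{(2Z)-4-[(1R,3S)-3-bromo-2,2-dimethyl-6-methylidenecyclohexyl]but-2-en-2-yl}-2,2-dimethyl-1,3-dioxolane, via phosphorus ylide 22 (not isolated)
Conditions: KN(SiMe3)2, THF, −78 → 0 °C; then 21, −78 °C → rt
Reagents that add atoms: none
Why: Wittig olefination of an α-alkoxy methyl ketone with a non-stabilised ylide at low temperature is known to favour the (Z)-trisubstituted alkene (C5 cis to the oxygenated C2); C2 comes unchanged from the glycerate, its descriptor changing from R to S only through the priority rules.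

Step 18
Reactants: 23 (4S)-4-{(2Z)-4-[(1R,3S)-3-bromo-2,2-dimethyl-6-methylidenecyclohexyl]but-2-en-2-yl}-2,2-dimethyl-1,3-dioxolane
Product: 24 (2S,3Z)-5-[(1R,3S)-3-bromo-2,2-dimethyl-6-methylidenecyclohexyl]-3-methylpent-3-ene-1,2-diol
Conditions: AcOH/H2O (4:1), 40 °C
Reagents that add atoms: none
Why: Mild acid-catalysed acetal hydrolysis frees the 1,2-diol without ionising the allylic C2–O bond or moving the methylidene into the ring.

Step 19
Reactants: 24 (2S,3Z)-5-[(1R,3S)-3-bromo-2,2-dimethyl-6-methylidenecyclohexyl]-3-methylpent-3-ene-1,2-diol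
Product: 25 (2S,3Z)-5-[(1R,3S)-3-bromo-2,2-dimethyl-6-methylidenecyclohexyl]-2-hydroxy-3-methylpent-3-en-1-yl 4-methylbenzenesulfonate
Conditions: TsCl, Bu2SnO (2 mol %), Et3N, CH2Cl2, 0 °C → rt
Reagents that add atoms: 4-methylbenzenesulfonyl chloride, Cc1ccc(cc1)S(=O)(=O)Cl
Why: Tin-catalysed regioselective sulfonylation through the stannylene acetal activates only the primary hydroxyl of the terminal 1,2-diol.

Step 20
Reactants: 25 (2S,3Z)-5-[(1R,3S)-3-bromo-2,2-dimethyl-6-methylidenecyclohexyl]-2-hydroxy-3-methylpent-3-en-1-yl 4-methylbenzenesulfonate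
Product: 26 (2S,3Z)-1-bromo-5-[(1R,3S)-3-bromo-2,2-dimethyl-6-methylidenecyclohexyl]-3-methylpent-3-en-2-ol
Conditions: LiBr, acetone, 50 °C
Reagents that add atoms: lithium bromide, [Li+].[Br-]
Why: Finkelstein-type SN2 displacement of the primary tosylate by bromide under neutral conditions gives the bromohydrin without epoxide formation and without touching C2.

**Compound list**

1 | pent-4-yn-1-ol | C#CCCCO | starting material
2 | 4-iodopent-4-en-1-ol | C=C(I)CCCO | intermediate
3 | 4-iodopent-4-enal | C=C(I)CCC=O | intermediate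
4 | 1-methoxy-2-methyl-1-(trimethylsilyloxy)prop-1-ene | COC(O[Si](C)(C)C)=C(C)C | starting material
5 | methyl (3S)-6-iodo-2,2-dimethyl-3-(trimethylsilyloxy)hept-6-enoate | C=C(I)CC[C@H](O[Si](C)(C)C)C(C)(C)C(=O)OC | intermediate
6 | methyl (3S)-3-hydroxy-6-iodo-2,2-dimethylhept-6-enoate | C=C(I)CC[C@H](O)C(C)(C)C(=O)OC | intermediate
7 | methyl (3S)-3-[(tert-butyldimethylsilyl)oxy]-6-iodo-2,2-dimethylhept-6-enoate | C=C(I)CC[C@H](O[Si](C)(C)C(C)(C)C)C(C)(C)C(=O)OC | intermediate
8 | (3S)-3-[(tert-butyldimethylsilyl)oxy]-6-iodo-2,2-dimethylhept-6-en-1-ol | C=C(I)CC[C@H](O[Si](C)(C)C(C)(C)C)C(C)(C)CO | intermediate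
9 | (3S)-3-[(tert-butyldimethylsilyl)oxy]-6-iodo-2,2-dimethylhept-6-enal | C=C(I)CC[C@H](O[Si](C)(C)C(C)(C)C)C(C)(C)C=O | intermediate
10 | triethyl phosphonoacetate | CCOC(=O)CP(=O)(OCC)OCC | starting material
11 | ethyl (2E,5S)-5-[(tert-butyldimethylsilyl)oxy]-8-iodo-4,4-dimethylnona-2,8-dienoate | C=C(I)CC[C@H](O[Si](C)(C)C(C)(C)C)C(C)(C)/C=C/C(=O)OCC | intermediate
12 | ethyl 2-[(1R,3S)-3-[(tert-butyldimethylsilyl)oxy]-2,2-dimethyl-6-methylidenecyclohexyl]acetate | C=C1CC[C@H](O[Si](C)(C)C(C)(C)C)C(C)(C)[C@@H]1CC(=O)OCC | intermediate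
13 | ethyl 2-[(1R,3S)-3-hydroxy-2,2-dimethyl-6-methylidenecyclohexyl]acetate | C=C1CC[C@H](O)C(C)(C)[C@@H]1CC(=O)OCC | intermediate
14 | ethyl 2-[(1R)-2,2-dimethyl-6-methylidene-3-oxocyclohexyl]acetate | C=C1CCC(=O)C(C)(C)[C@@H]1CC(=O)OCC | intermediate
15 | ethyl 2-[(1R,3R)-3-hydroxy-2,2-dimethyl-6-methylidenecyclohexyl]acetate | C=C1CC[C@@H](O)C(C)(C)[C@@H]1CC(=O)OCC | intermediate
16 | (1R,3R)-3-(2-hydroxyethyl)-2,2-dimethyl-4-methylidenecyclohexan-1-ol | C=C1CC[C@@H](O)C(C)(C)[C@@H]1CCO | intermediate
17 | (1S,3R)-1-bromo-3-(2-bromoethyl)-2,2-dimethyl-4-methylidenecyclohexane | C=C1CC[C@H](Br)C(C)(C)[C@@H]1CCBr | intermediate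
18 | {2-[(1R,3S)-3-bromo-2,2-dimethyl-6-methylidenecyclohexyl]ethyl}triphenylphosphonium bromide | C=C1CC[C@H](Br)C(C)(C)[C@@H]1CC[P+](c1ccccc1)(c1ccccc1)c1ccccc1.[Br-] | intermediate
19 | methyl (4R)-2,2-dimethyl-1,3-dioxolane-4-carboxylate | COC(=O)[C@H]1COC(C)(C)O1 | starting material
20 | (4R)-N-methoxy-N,2,2-trimethyl-1,3-dioxolane-4-carboxamide | CON(C)C(=O)[C@H]1COC(C)(C)O1 | intermediate
21 | 1-[(4R)-2,2-dimethyl-1,3-dioxolan-4-yl]ethan-1-one | CC(=O)[C@H]1COC(C)(C)O1 | intermediate
22 | {2-[(1R,3S)-3-bromo-2,2-dimethyl-6-methylidenecyclohexyl]ethylidene}triphenylphosphorane | C=C1CC[C@H](Br)C(C)(C)[C@@H]1CC=P(c1ccccc1)(c1ccccc1)c1ccccc1 | intermediate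
23 | (4S)-4-{(2Z)-4-[(1R,3S)-3-bromo-2,2-dimethyl-6-methylidenecyclohexyl]but-2-en-2-yl}-2,2-dimethyl-1,3-dioxolane | C=C1CC[C@H](Br)C(C)(C)[C@@H]1C/C=C(/C)[C@H]1COC(C)(C)O1 | intermediate
24 | (2S,3Z)-5-[(1R,3S)-3-bromo-2,2-dimethyl-6-methylidenecyclohexyl]-3-methylpent-3-ene-1,2-diol | C=C1CC[C@H](Br)C(C)(C)[C@@H]1C/C=C(/C)[C@H](O)CO | intermediate
25 | (2S,3Z)-5-[(1R,3S)-3-bromo-2,2-dimethyl-6-methylidenecyclohexyl]-2-hydroxy-3-methylpent-3-en-1-yl 4-methylbenzenesulfonate | C=C1CC[C@H](Br)C(C)(C)[C@@H]1C/C=C(/C)[C@H](O)COS(=O)(=O)c1ccc(C)cc1 | intermediate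
26 | (2S,3Z)-1-bromo-5-[(1R,3S)-3-bromo-2,2-dimethyl-6-methylidenecyclohexyl]-3-methylpent-3-en-2-ol | C=C1CC[C@H](Br)C(C)(C)[C@@H]1C/C=C(/C)[C@H](O)CBr | target

**Step count and risks**

Total step count: 20. Longest linear sequence: 18 steps (steps 1–14, then 17–20); steps 15 and 16 form a two-step side branch to ketone 21.

Steps most likely to fail:

Step 8 (radical ring closure). Hydrogen transfer from the stannane to the alkenyl radical may overtake ring closure, and facial discrimination at C6 may be modest, which would later erode enantiomeric purity if the epimers are not separated. The fallback sets out from 11 and comes back at 12. The same C6–C7 bond is made by a nickel-mediated intramolecular conjugate addition: Ni(cod)2 (zerovalent nickel, stoichiometric), Et3N, MeCN, rt inserts into the C7–I bond, the alkenylnickel species adds 6-exo to the enoate, and the nickel enolate is quenched with Et3SiH or aqueous NH4Cl. No hydrogen-atom donor competes with closure, and the organometallic transition state gives a second, independent chance of facial control. This path makes no new compound (F0).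

Step 13 (substitution at C10). Bimolecular displacement at the carbinol beside the quaternary carbon is slow and may be overtaken by E2 loss of the activated oxygen toward C9 or by methyl migration from C11. The fallback sets out from 16 and comes back at 17, separating activation from substitution. The primary carbinol alone is brominated (CBr4 1.1 equiv, PPh3, CH2Cl2, 0 °C) to give (1R,3R)-3-(2-bromoethyl)-2,2-dimethyl-4-methylidenecyclohexan-1-ol F1. The axial secondary carbinol is then esterified (ClCH2SO2Cl, pyridine, 0 °C) to (1R,3R)-3-(2-bromoethyl)-2,2-dimethyl-4-methylidenecyclohexyl chloromethanesulfonate F2. This isolated sulfonate is displaced with Bu4NBr in toluene at 60–80 °C, where exchange at the primary bromide is degenerate, to give 17 with inversion; leaving group and bromide source can be tuned independently.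

Step 17 (Wittig olefination). The ylide may deprotonate the α-alkoxy ketone, eroding configuration at C2 and lowering conversion, and Z-selectivity may be incomplete. The fallback sets out from 17 and comes back at the target 26, building the alkene from the other side and creating C2 by reagent control.
- The primary bromide of 17 is oxidised with Me3NO in DMSO at rt (Kornblum-type) to 2-[(1R,3S)-3-bromo-2,2-dimethyl-6-methylidenecyclohexyl]acetaldehyde F3.
- Still–Gennari olefination with methyl 2-[bis(2,2,2-trifluoroethoxy)phosphoryl]propanoate, KN(SiMe3)2, 18-crown-6, THF, −78 °C gives methyl (2Z)-4-[(1R,3S)-3-bromo-2,2-dimethyl-6-methylidenecyclohexyl]-2-methylbut-2-enoate F4.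
- MeNH(OMe)·HCl and iPrMgCl in THF at −20 °C give (2Z)-4-[(1R,3S)-3-bromo-2,2-dimethyl-6-methylidenecyclohexyl]-N-methoxy-N,2-dimethylbut-2-enamide F5.
- LiCH2Br (from CH2Br2 and MeLi·LiBr, THF, −78 °C) converts the amide into (3Z)-1-bromo-5-[(1R,3S)-3-bromo-2,2-dimethyl-6-methylidenecyclohexyl]-3-methylpent-3-en-2-one F6.
- Corey–Bakshi–Shibata reduction of F6 with (S)-Me-CBS and catecholborane (alkenyl group large, CH2Br small) should give the (2S)-bromohydrin 26 directly, with no epimerisable ketone and no acetonide.

Further compounds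
F0 | step 8 | none | none
F1 | step 13 | (1R,3R)-3-(2-bromoethyl)-2,2-dimethyl-4-methylidenecyclohexan-1-ol | C=C1CC[C@@H](O)C(C)(C)[C@@H]1CCBr
F2 | step 13 | (1R,3R)-3-(2-bromoethyl)-2,2-dimethyl-4-methylidenecyclohexyl chloromethanesulfonate | C=C1CC[C@@H](OS(=O)(=O)CCl)C(C)(C)[C@@H]1CCBr
F3 | step 17 | 2-[(1R,3S)-3-bromo-2,2-dimethyl-6-methylidenecyclohexyl]acetaldehyde | C=C1CC[C@H](Br)C(C)(C)[C@@H]1CC=O
F4 | step 17 | methyl (2Z)-4-[(1R,3S)-3-bromo-2,2-dimethyl-6-methylidenecyclohexyl]-2-methylbut-2-enoate | C=C1CC[C@H](Br)C(C)(C)[C@@H]1C/C=C(/C)C(=O)OC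
F5 | step 17 | (2Z)-4-[(1R,3S)-3-bromo-2,2-dimethyl-6-methylidenecyclohexyl]-N-methoxy-N,2-dimethylbut-2-enamide | C=C1CC[C@H](Br)C(C)(C)[C@@H]1C/C=C(/C)C(=O)N(C)OC
F6 | step 17 | (3Z)-1-bromo-5-[(1R,3S)-3-bromo-2,2-dimethyl-6-methylidenecyclohexyl]-3-methylpent-3-en-2-one | C=C1CC[C@H](Br)C(C)(C)[C@@H]1C/C=C(/C)C(=O)CBr
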